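**Retrosynthetic overview**

- The plan rests on ring A (C3a, C4, C5, C6, C7, C7a in benzofuran numbering): O1 on C7a and the methoxy group on C7 are adjacent, the propenyl group is on C5, and C4 and C6 carry hydrogen.
- The C4–H bond is made last from C4–OTf, which comes from a C4–OH; this extra oxygen is the CO-derived carbon of the annulation.
- Ring A is disconnected at C7–C6, C5–C4 and C4–C3a into a chromium methoxycarbene on C7a of a 2,3-dihydrofuran, (E)-pent-3-en-1-yne and one CO ligand (Dötz benzannulation).
- The carbene comes from the trans-2-aryl-3-methyl-2,3-dihydrofuran (C5 lithiation, Cr(CO)6, O-methylation). The dihydrofuran comes from molybdenum-catalysed cycloisomerisation of an anti alkynol. The alkynol comes from allenylzinc propargylation of 3,4,5-trimethoxybenzaldehyde with (S)-but-3-yn-2-yl mesylate, which sets both stereocentres; the enyne comes from crotonaldehyde.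
- Ring order: the trimethoxyphenyl ring is bought, the dihydrofuran ring is closed in step 3, ring A in step 6.

Key step: step 6

Remark: atom numbers follow 2,3-dihydro-1-benzofuran (O1, C2, C3, C3a, C4 to C7, C7a). The target is the trans (2R,3R) isomer. The volatile enyne 12 is handled as a titrated solution and not isolated neat.

**Step 1**
Reactants: 1 (S)-but-3-yn-2-ol
Product: 2 (S)-but-3-yn-2-yl methanesulfonate
Conditions: MsCl, Et3N, CH2Cl2, −78 to 0 °C
Reagents that add atoms: methanesulfonyl chloride, CS(=O)(=O)Cl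
Why: Mesylation takes place at oxygen and does not touch the C–O stereocentre, so the (S) configuration is kept.

**Step 2**
Reactants: 2 (S)-but-3-yn-2-yl methanesulfonate; 3 3,4,5-trimethoxybenzaldehyde
Product: 5 (1R,2R)-2-methyl-1-(3,4,5-trimethoxyphenyl)but-3-yn-1-ol, via (M)-buta-1,2-dienylzinc methanesulfonate 4 (not isolated)
Conditions: Pd(OAc)2 (5 mol %), PPh3 (5 mol %), Et2Zn (3 equiv), THF, −78 to −20 °C; aq NH4Cl
Reagents that add atoms: none
Why: Marshall propargylation: zerovalent palladium opens the mesylate by anti SN2' attack, Et2Zn transmetalates the allenylpalladium to the (M)-allenylzinc, and its SE2' addition through a cyclic transition state with the aryl group anti to the allenyl methyl should give the anti alcohol, so that C2 derives from the (S) centre of 2 by net inversion and C1 from the transition-state geometry.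

**Step 3**
Reactants: 5 (1R,2R)-2-methyl-1-(3,4,5-trimethoxyphenyl)but-3-yn-1-ol
Product: 6 (2R,3R)-3-methyl-2-(3,4,5-trimethoxyphenyl)-2,3-dihydrofuran
Conditions: Mo(CO)6 (25 mol %), Et3N, Et2O, hν (350 nm), then 5, rt
Reagents that add atoms: none
Why: Endo-selective alkynol cycloisomerisation: Et3N·Mo(CO)5 converts the terminal alkyne into a molybdenum vinylidene, the hydroxyl group attacks its electrophilic α-carbon and protodemetalation gives the cyclic enol ether without touching either stereocentre.

**Step 4**
Reactants: 6 (2R,3R)-3-methyl-2-(3,4,5-trimethoxyphenyl)-2,3-dihydrofuran; 7 chromium hexacarbonyl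
Product: 10 pentacarbonyl{methoxy[(4R,5R)-4-methyl-5-(3,4,5-trimethoxyphenyl)-4,5-dihydrofuran-2-yl]carbene}chromium, via 5-lithio dihydrofuran 8 (not isolated), via lithium acylchromate 9 (not isolated)
Conditions: t-BuLi, THF, −78 to 0 °C; Cr(CO)6, Et2O, 0 °C to rt; MeOTf, CH2Cl2, 0 °C to rt
Reagents that add atoms: methyl trifluoromethanesulfonate, COS(=O)(=O)C(F)(F)F
Why: Fischer carbene synthesis: the vinylic C–H next to the ring oxygen (C5 of 6) is the site that t-BuLi deprotonates in cyclic enol ethers, the vinyllithium adds to a CO ligand of Cr(CO)6, and the acylchromate is methylated at oxygen by the hard electrophile MeOTf.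

**Step 5**
Reactants: 11 (E)-crotonaldehyde
Product: 12 (E)-pent-3-en-1-yne
Conditions: TMSCHN2, n-BuLi, THF, −78 °C to rt; H2O; codistilled with THF and used as a titrated solution
Reagents that add atoms: trimethylsilyldiazomethane, C[Si](C)(C)C=[N+]=[N-]
Why: Colvin rearrangement: lithiated trimethylsilyldiazomethane adds 1,2 to the aldehyde, Peterson elimination and loss of N2 give an alkylidene carbene, and a 1,2-hydrogen shift gives the terminal alkyne without moving the (E) double bond, with no alkoxide present that could add to the enal.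

**Step 6**
Reactants: 10 pentacarbonyl{methoxy[(4R,5R)-4-methyl-5-(3,4,5-trimethoxyphenyl)-4,5-dihydrofuran-2-yl]carbene}chromium; 12 (E)-pent-3-en-1-yne
Product: 14 (2R,3R)-7-methoxy-3-methyl-5-[(E)-prop-1-enyl]-2-(3,4,5-trimethoxyphenyl)-2,3-dihydro-1-benzofuran-4-ol, via Cr(CO)3-bound phenol 13 (not isolated)
Conditions: 12 (2–3 equiv), THF, 50 °C, sealed tube, Ar; then air, daylight, Et2O, rt
Reagents that add atoms: none
Why: Loss of one CO from 10 at 50 °C frees a site for 12, whose triple bond inserts into the Cr=C bond with its unsubstituted carbon bonded to the carbene carbon (C7–C6), and insertion of a CO ligand into the resulting vinylcarbene gives a chromium-bound dienylketene (C5–C4). Ring A is then closed by 6π electrocyclisation of this ketene onto the enol ether β-carbon (C4–C3a), and enolisation of the cyclohexadienone gives the phenol as its Cr(CO)3 complex 13, which air and light should demetalate to 14. The closest known reaction is the Dötz benzannulation of alkenyl(alkoxy)carbene complexes, cyclic enol ether carbenes included, with terminal alkynes. No stereocentre is formed; C2 and C3 are sp3 spectators without an acidic hydrogen and should pass unchanged under the neutral conditions. The step needs regioselective alkyne insertion and selection of the triple bond over the double bond of 12: the first is secured sterically by the terminal alkyne, whose substituted carbon ends next to the CO-derived carbon so that the propenyl group sits on C5, and the second by the much stronger binding of an alkyne at the vacant site on chromium.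

**Step 7**
Reactants: 14 (2R,3R)-7-methoxy-3-methyl-5-[(E)-prop-1-enyl]-2-(3,4,5-trimethoxyphenyl)-2,3-dihydro-1-benzofuran-4-ol
Product: 15 (2R,3R)-7-methoxy-3-methyl-5-[(E)-prop-1-enyl]-2-(3,4,5-trimethoxyphenyl)-2,3-dihydro-1-benzofuran-4-yl trifluoromethanesulfonate
Conditions: Tf2O, pyridine, CH2Cl2, −20 to 0 °C
Reagents that add atoms: trifluoromethanesulfonic anhydride, O=S(=O)(OS(=O)(=O)C(F)(F)F)C(F)(F)F
Why: Aryl triflate formation by O-sulfonylation: Tf2O is small enough for the di-ortho-substituted phenol, and pyridine buffers the acid so that the propenyl group and the benzylic ether should be left alone.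

**Step 8**
Reactants: 15 (2R,3R)-7-methoxy-3-methyl-5-[(E)-prop-1-enyl]-2-(3,4,5-trimethoxyphenyl)-2,3-dihydro-1-benzofuran-4-yl trifluoromethanesulfonate
Product: 16 (2R,3R)-7-methoxy-3-methyl-5-[(E)-prop-1-enyl]-2-(3,4,5-trimethoxyphenyl)-2,3-dihydro-1-benzofuran (CNP0219898.1)
Conditions: Pd(OAc)2 (10 mol %), dppp (10 mol %), Et3N, HCO2H, DMF, 70 °C
Reagents that add atoms: none
Why: Palladium-catalysed formate reduction of an aryl triflate: oxidative addition of zerovalent palladium into the C4–O bond, exchange of triflate for formate, loss of CO2 and C–H reductive elimination replace the oxygen by hydrogen and should leave the methyl ethers, the (E)-propenyl group and both stereocentres untouched.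

**Compound list**

1 | (S)-but-3-yn-2-ol | C#C[C@H](C)O | starting material
2 | (S)-but-3-yn-2-yl methanesulfonate | C#C[C@H](C)OS(C)(=O)=O | intermediate
3 | 3,4,5-trimethoxybenzaldehyde | COc1cc(C=O)cc(OC)c1OC | starting material
4 | (M)-buta-1,2-dienylzinc methanesulfonate | [H]C(C)=[C@@]=C([H])[Zn]OS(C)(=O)=O | intermediate
5 | (1R,2R)-2-methyl-1-(3,4,5-trimethoxyphenyl)but-3-yn-1-ol | C#C[C@@H](C)[C@H](c1cc(OC)c(OC)c(OC)c1)O | intermediate
6 | (2R,3R)-3-methyl-2-(3,4,5-trimethoxyphenyl)-2,3-dihydrofuran | C1=C[C@@H](C)[C@H](c2cc(OC)c(OC)c(OC)c2)O1 | intermediate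
7 | chromium hexacarbonyl | O=C=[Cr](=C=O)(=C=O)(=C=O)(=C=O)=C=O | starting material
8 | [(4R,5R)-4-methyl-5-(3,4,5-trimethoxyphenyl)-4,5-dihydrofuran-2-yl]lithium | [Li]C1=C[C@@H](C)[C@H](c2cc(OC)c(OC)c(OC)c2)O1 | intermediate
9 | lithium pentacarbonyl{[(4R,5R)-4-methyl-5-(3,4,5-trimethoxyphenyl)-4,5-dihydrofuran-2-yl]carbonyl}chromate | [Li+].[O-]C(=[Cr](=C=O)(=C=O)(=C=O)(=C=O)=C=O)C1=C[C@@H](C)[C@H](c2cc(OC)c(OC)c(OC)c2)O1 | intermediate
10 | pentacarbonyl{methoxy[(4R,5R)-4-methyl-5-(3,4,5-trimethoxyphenyl)-4,5-dihydrofuran-2-yl]carbene}chromium | COC(=[Cr](=C=O)(=C=O)(=C=O)(=C=O)=C=O)C1=C[C@@H](C)[C@H](c2cc(OC)c(OC)c(OC)c2)O1 | intermediate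
11 | (E)-crotonaldehyde | C/C=C/C=O | starting material
12 | (E)-pent-3-en-1-yne | C/C=C/C#C | intermediate
13 | tricarbonyl{η6-(2R,3R)-7-methoxy-3-methyl-5-[(E)-prop-1-enyl]-2-(3,4,5-trimethoxyphenyl)-2,3-dihydro-1-benzofuran-4-ol}chromium (Cr(CO)3 on ring A, either face; the hapticity is written as two parts) | C/C=C/c1cc(OC)c2c(c1O)[C@@H](C)[C@H](c1cc(OC)c(OC)c(OC)c1)O2.O=C=[Cr](=C=O)=C=O | intermediate
14 | (2R,3R)-7-methoxy-3-methyl-5-[(E)-prop-1-enyl]-2-(3,4,5-trimethoxyphenyl)-2,3-dihydro-1-benzofuran-4-ol | C/C=C/c1cc(OC)c2c(c1O)[C@@H](C)[C@H](c1cc(OC)c(OC)c(OC)c1)O2 | intermediate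
15 | (2R,3R)-7-methoxy-3-methyl-5-[(E)-prop-1-enyl]-2-(3,4,5-trimethoxyphenyl)-2,3-dihydro-1-benzofuran-4-yl trifluoromethanesulfonate | C/C=C/c1cc(OC)c2c(c1OS(=O)(=O)C(F)(F)F)[C@@H](C)[C@H](c1cc(OC)c(OC)c(OC)c1)O2 | intermediate
16 | (2R,3R)-7-methoxy-3-methyl-5-[(E)-prop-1-enyl]-2-(3,4,5-trimethoxyphenyl)-2,3-dihydro-1-benzofuran | C/C=C/c1cc(OC)c2c(c1)[C@@H](C)[C@H](c1cc(OC)c(OC)c(OC)c1)O2 | target

**Step count**

Total steps: 8. Longest linear sequence: 7 steps (steps 1, 2, 3, 4, 6, 7, 8); step 5 is the one-step side branch.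

**Steps most likely to fail**

1. Step 4. The base may deprotonate the benzylic C2–H (next to oxygen and aryl) or an aryl C–H ortho to a methoxy group in competition with the vinylic C5–H, which would give mixed acylchromates or ring-degraded material. Fallback: the vinyllithium is made by tin–lithium exchange and not by deprotonation. Alkynol 5 would be cyclised with stoichiometric W(CO)5·THF (from W(CO)6, hν, THF) in the presence of Et3N and Bu3SnOTf; the tungsten vinylidene closes to an alkenyl tungstate that is stannylated in place, giving tributyl[(4R,5R)-4-methyl-5-(3,4,5-trimethoxyphenyl)-4,5-dihydrofuran-2-yl]stannane F1. Treatment of this stannane with n-BuLi in THF at −78 °C should give the vinyllithium regiospecifically, at a temperature at which neither competing C–H is attacked. The fallback sets out from 5 and rejoins the route at 8, before the addition of Cr(CO)6.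

2. Step 6. The conjugated enyne may oligomerise on chromium, the vinylketene may be diverted to non-aromatic products, or the volatile alkyne may be lost before it inserts. Fallback: the propenyl group is carried through the annulation as an allyl group. Carbene 10 would be annulated under the conditions of step 6 with the skipped enyne pent-1-en-4-yne F2, which behaves as a simple alkyl-substituted terminal alkyne, to give (2R,3R)-7-methoxy-3-methyl-5-(prop-2-enyl)-2-(3,4,5-trimethoxyphenyl)-2,3-dihydro-1-benzofuran-4-ol F3. Triflation (Tf2O, pyridine) would give the corresponding 4-yl trifluoromethanesulfonate F4, and Pd(OAc)2/dppp/HCO2H/Et3N reduction would give (2R,3R)-7-methoxy-3-methyl-5-(prop-2-enyl)-2-(3,4,5-trimethoxyphenyl)-2,3-dihydro-1-benzofuran F5. Isomerisation of the allyl group into conjugation with RuHCl(CO)(PPh3)3 in toluene at 80 °C, which favours the (E)-propenyl arene thermodynamically, returns to the target. The fallback sets out from 10 and rejoins at 16.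

3. Step 8. Oxidative addition into the hindered, electron-rich triflate may be slow enough for S–O cleavage back to the phenol to compete, and the palladium hydride may add to the propenyl double bond and reduce it or scramble its geometry. Fallback: the oxygen is removed without a palladium hydride. Triflate 15 would undergo Miyaura borylation (B2pin2, KOAc, Pd(OAc)2 with XPhos, dioxane, 90 °C) to 2-[(2R,3R)-7-methoxy-3-methyl-5-[(E)-prop-1-enyl]-2-(3,4,5-trimethoxyphenyl)-2,3-dihydro-1-benzofuran-4-yl]-4,4,5,5-tetramethyl-1,3,2-dioxaborolane F6. Base-mediated protodeboronation (aq KOH, dioxane, 90 °C), which is fast for di-ortho-substituted electron-rich arylboron compounds, would then give the target. The fallback sets out from 15 and rejoins at 16.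

**Further compounds**

F1 | step 4 | tributyl[(4R,5R)-4-methyl-5-(3,4,5-trimethoxyphenyl)-4,5-dihydrofuran-2-yl]stannane | CCCC[Sn](CCCC)(CCCC)C1=C[C@@H](C)[C@H](c2cc(OC)c(OC)c(OC)c2)O1
F2 | step 6 | pent-1-en-4-yne | C=CCC#C
F3 | step 6 | (2R,3R)-7-methoxy-3-methyl-5-(prop-2-enyl)-2-(3,4,5-trimethoxyphenyl)-2,3-dihydro-1-benzofuran-4-ol | C=CCc1cc(OC)c2c(c1O)[C@@H](C)[C@H](c1cc(OC)c(OC)c(OC)c1)O2
F4 | step 6 | (2R,3R)-7-methoxy-3-methyl-5-(prop-2-enyl)-2-(3,4,5-trimethoxyphenyl)-2,3-dihydro-1-benzofuran-4-yl trifluoromethanesulfonate | C=CCc1cc(OC)c2c(c1OS(=O)(=O)C(F)(F)F)[C@@H](C)[C@H](c1cc(OC)c(OC)c(OC)c1)O2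
F5 | step 6 | (2R,3R)-7-methoxy-3-methyl-5-(prop-2-enyl)-2-(3,4,5-trimethoxyphenyl)-2,3-dihydro-1-benzofuran | C=CCc1cc(OC)c2c(c1)[C@@H](C)[C@H](c1cc(OC)c(OC)c(OC)c1)O2
F6 | step 8 | 2-[(2R,3R)-7-methoxy-3-methyl-5-[(E)-prop-1-enyl]-2-(3,4,5-trimethoxyphenyl)-2,3-dihydro-1-benzofuran-4-yl]-4,4,5,5-tetramethyl-1,3,2-dioxaborolane | C/C=C/c1cc(OC)c2c(c1B1OC(C)(C)C(C)(C)O1)[C@@H](C)[C@H](c1cc(OC)c(OC)c(OC)c1)O2
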